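**Plan**

1. Retrosynthesis (chromene numbering O1, C2–C4, C4a, C5–C8, C8a; Ts = 4-methylphenylsulfonyl): the two N–Ts bonds are cut last, the pyran ring is opened at O1–C2 and C4–C4a (prenal), the C6–O bond is removed (para-oxidation of a phenol), and the C7 O–methyl bond is cut back to an O–silyl bond.
2. The central benzene ring is then cut at C8a–C8, C7–C6 and C4a–C8a into a 3-indolylcyclobutenone and an indolyl siloxyalkyne, both made from one alkyne, 3-ethynyl-1-tosylindole, which comes from indole.
3. Feature that permits this cut: C8a(O)–C8(indolyl)–C7(O) is a 2-aryl resorcinol unit, the second indolyl sits on C5 meta to both oxygens, and C6 and C4a can be CH when the ring is made, which is the pattern a cyclobutenone/ynol ether benzannulation delivers.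
4. Forward order: the indole rings are present from the start, the central benzene ring arises in step 7, its oxidation level and the methyl ether are set in steps 8 to 11, the pyran ring closes in step 12, and the nitrogens are freed in step 13.
5. Downstream regiochemistry is fixed by structure: the desilylated resorcinol is symmetric about the C8···C5 axis, so para-oxidation has one outcome, and in the hydroquinone only the C8a hydroxyl has a free ortho carbon (C4a).
6. Stereochemistry: kumbicin C has no stereocentre and no stereogenic double bond, so no stereocontrol is needed.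

Key step: step 7

**Route**

Step 1
Reactants: 1 indole
Product: 3 N-tosyl-3-iodoindole, via 3-iodoindole 2 (not isolated)
Conditions: I2, KOH, DMF, rt; then TsCl, 0 °C to rt
Reagents that add atoms: iodine, II; p-toluenesulfonyl chloride (TsCl), Cc1ccc(cc1)S(=O)(=O)Cl
Why: Electrophilic iodination of indole is selective for C3, and the potassium indolide is then N-sulfonylated in the same flask (iodination followed by N-tosylation), so the labile 3-iodoindole is never isolated.

Step 2
Reactants: 3 N-tosyl-3-iodoindole; 4 trimethylsilylacetylene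
Product: 5 N-tosyl-3-[(trimethylsilyl)ethynyl]indole
Conditions: PdCl2(PPh3)2 (cat.), CuI (cat.), Et3N, THF, rt to 50 °C
Reagents that add atoms: none
Why: Sonogashira coupling of 3-iodo-N-sulfonylindoles with terminal alkynes is routine, the electron-poor C–I bond adding readily to palladium.

Step 3
Reactants: 5 N-tosyl-3-[(trimethylsilyl)ethynyl]indole
Product: 6 N-tosyl-3-ethynylindole
Conditions: K2CO3 (cat.), MeOH/THF, rt
Reagents that add atoms: none
Why: Carbonate-catalysed methanolysis of the alkynyl C–Si bond (protodesilylation) is fast at room temperature, whereas an N-tosylindole without an acyl group at C3 survives these conditions.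

Step 4
Reactants: 6 N-tosyl-3-ethynylindole; 7 trichloroacetyl chloride
Product: 9 4,4-dichloro-3-(1-tosylindol-3-yl)cyclobut-2-en-1-one, via dichloroketene 8 (not isolated)
Conditions: Zn(Cu), Et2O/DME, 35 °C, slow addition of 7
Reagents that add atoms: none
Why: Dichloroketene, formed by zinc dechlorination of 7, adds to the terminal alkyne in a thermal [2+2] cycloaddition with its carbonyl carbon bonding to the unsubstituted alkyne carbon, while the sulfonylated indole 2,3-bond is too electron-poor to compete.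

Step 5
Reactants: 9 4,4-dichloro-3-(1-tosylindol-3-yl)cyclobut-2-en-1-one
Product: 10 3-(1-tosylindol-3-yl)cyclobut-2-en-1-one
Conditions: Zn, AcOH, TMEDA, EtOH, 0 °C to rt
Reagents that add atoms: none
Why: Zinc in buffered acetic acid removes both chlorines α to the carbonyl (reductive dehalogenation), and the TMEDA buffer prevents acid-induced opening of the strained enone.

Step 6
Reactants: 6 N-tosyl-3-ethynylindole
Product: 13 1-tosyl-3-[(triisopropylsilyloxy)ethynyl]indole, via lithium acetylide 11 (not isolated), via lithium ynolate 12 (not isolated)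
Conditions: LiN(SiMe3)2, THF, −78 °C; t-BuOOLi (from t-BuOOH and LiN(SiMe3)2), −78 to 0 °C; i-Pr3SiOTf, −78 to 0 °C
Reagents that add atoms: tert-butyl hydroperoxide, CC(C)(C)OO; triisopropylsilyl trifluoromethanesulfonate, CC(C)[Si](C(C)C)(C(C)C)OS(=O)(=O)C(F)(F)F
Why: The lithium acetylide attacks the electrophilic peroxide oxygen of t-BuOOLi to give the ynolate (acetylide oxidation), which the hard silyl triflate traps on oxygen, and the hindered amide base neither metalates C2 nor attacks the sulfonyl group.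

Step 7
Reactants: 10 3-(1-tosylindol-3-yl)cyclobut-2-en-1-one; 13 1-tosyl-3-[(triisopropylsilyloxy)ethynyl]indole
Product: 18 2,5-bis(1-tosylindol-3-yl)-3-(triisopropylsilyloxy)phenol, via vinylketene 14 (not isolated), via 4-alkenylcyclobutenone 15 (not isolated), via dienylketene 16 (not isolated), via cyclohexadienone 17 (not isolated)
Conditions: toluene, 80 °C, then 110 °C, argon
Reagents that add atoms: none
Why: At 80 °C cyclobutenone 10 opens by 4π electrocyclic cleavage to vinylketene 14, and the aryl-bearing carbon of 13, made nucleophilic by the remote siloxy oxygen, attacks the ketene carbonyl carbon in a regiospecific [2+2] cycloaddition that forms C8a–C8 and C6–C7 and closes the four-membered ring of 15. Ring 15 reopens (4π) to dienylketene 16, the benzene ring is closed by a thermally allowed disrotatory 6π electrocyclization that forms C4a–C8a, and dienone 17 tautomerizes to phenol 18. The closest known reaction type is the Danheiser benzannulation of cyclobutenones with siloxyalkynes, which gives resorcinol monosilyl ethers. No stereocentre remains, the one in 15 being lost on ring opening. The step needs a single orientation of the alkyne toward the ketene, and the polarization by the siloxy group secures it, so that the alkyne indolyl ends up between the two oxygens and the cyclobutenone indolyl meta to both. The triisopropylsilyl group is chosen to resist silyl migration and the tosyl groups keep both indoles inert toward the ketenes; the labels C8a/C7 and C4a/C6 stay interchangeable until step 9.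

Step 8
Reactants: 18 2,5-bis(1-tosylindol-3-yl)-3-(triisopropylsilyloxy)phenol
Product: 19 2,5-bis(1-tosylindol-3-yl)benzene-1,3-diol
Conditions: Bu4NF, AcOH, THF, 0 °C to rt
Reagents that add atoms: none
Why: Fluoride cleaves the aryl silyl ether (desilylation), and buffering with acetic acid keeps the resorcinol protonated and the N-tosyl groups untouched.

Step 9
Reactants: 19 2,5-bis(1-tosylindol-3-yl)benzene-1,3-diol
Product: 20 2-hydroxy-3,6-bis(1-tosylindol-3-yl)-1,4-benzoquinone
Conditions: (KSO3)2NO, KH2PO4, acetone/H2O, 0 °C to rt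
Reagents that add atoms: potassium nitrosodisulfonate (KSO3)2NO, [K+].[K+].[O]N(S(=O)(=O)[O-])S(=O)(=O)[O-]
Why: In the Teuber oxidation the nitroxide converts a phenol with a free para position into the para-quinone, and because 19 is symmetric about the axis through its two indolyl-bearing carbons both para positions give the same hydroxyquinone, the oxidized carbon thereby becoming C6.

Step 10
Reactants: 20 2-hydroxy-3,6-bis(1-tosylindol-3-yl)-1,4-benzoquinone
Product: 21 2-methoxy-3,6-bis(1-tosylindol-3-yl)-1,4-benzoquinone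
Conditions: Me2SO4, K2CO3, acetone, 56 °C
Reagents that add atoms: dimethyl sulfate, COS(=O)(=O)OC
Why: The potassium salt of a 3-substituted 2-hydroxy-1,4-quinone is alkylated on oxygen by dimethyl sulfate (O-methylation of a vinylogous acid), since C-methylation would create a quaternary carbon and the para-quinone ether is the more stable O-methyl isomer.

Step 11
Reactants: 21 2-methoxy-3,6-bis(1-tosylindol-3-yl)-1,4-benzoquinone
Product: 22 2-methoxy-3,6-bis(1-tosylindol-3-yl)benzene-1,4-diol
Conditions: Na2S2O4, THF/H2O, rt, argon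
Reagents that add atoms: none
Why: Dithionite reduces para-quinones to hydroquinones in a two-phase mixture (quinone reduction) without affecting sulfonamides, and the air-sensitive product is carried on at once.

Step 12
Reactants: 22 2-methoxy-3,6-bis(1-tosylindol-3-yl)benzene-1,4-diol; 23 3-methylbut-2-enal (prenal)
Product: 26 7-methoxy-2,2-dimethyl-5,8-bis(1-tosylindol-3-yl)-2H-chromen-6-ol, via benzodioxaborin 24 (not isolated), via ortho-quinone methide 25 (not isolated)
Conditions: PhB(OH)2, AcOH, toluene, 110 °C, azeotropic removal of water, argon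
Reagents that add atoms: none
Why: Phenylboronic acid esterifies the hydroxyl that has a free ortho carbon and delivers prenal to that carbon (C4a), dioxaborin 24 fragments to ortho-quinone methide 25, and oxa-6π electrocyclization closes the pyran ring (boronic acid-mediated chromene annulation of a phenol with an enal), while the other hydroxyl, flanked by methoxy and indolyl, cannot react.

Step 13
Reactants: 26 7-methoxy-2,2-dimethyl-5,8-bis(1-tosylindol-3-yl)-2H-chromen-6-ol
Product: 27 kumbicin C
Conditions: KOH, dioxane/H2O (degassed), 90 °C, argon; aq. NH4Cl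
Reagents that add atoms: none
Why: Hydroxide attacks the sulfonyl sulfur of both N-tosylindoles and releases the indolide anions (sulfonamide hydrolysis), the alcohol-free medium avoiding alkyl tosylates that could alkylate the phenoxide, and exclusion of air protecting the electron-rich phenol.

**Compound list**

1 | indole | c1ccc2[nH]ccc2c1 | starting material
2 | 3-iodo-1H-indole | Ic1c[nH]c2ccccc12 | intermediate
3 | 3-iodo-1-tosylindole | Cc1ccc(cc1)S(=O)(=O)n1cc(I)c2ccccc12 | intermediate
4 | trimethylsilylacetylene | C#C[Si](C)(C)C | starting material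
5 | 1-tosyl-3-[(trimethylsilyl)ethynyl]indole | Cc1ccc(cc1)S(=O)(=O)n1cc(C#C[Si](C)(C)C)c2ccccc12 | intermediate
6 | 3-ethynyl-1-tosylindole | Cc1ccc(cc1)S(=O)(=O)n1cc(C#C)c2ccccc12 | intermediate
7 | trichloroacetyl chloride | O=C(Cl)C(Cl)(Cl)Cl | starting material
8 | dichloroketene | O=C=C(Cl)Cl | intermediate
9 | 4,4-dichloro-3-(1-tosylindol-3-yl)cyclobut-2-en-1-one | O=C1C=C(c2cn(S(=O)(=O)c3ccc(C)cc3)c3ccccc23)C1(Cl)Cl | intermediate
10 | 3-(1-tosylindol-3-yl)cyclobut-2-en-1-one | O=C1C=C(C1)c1cn(S(=O)(=O)c2ccc(C)cc2)c2ccccc12 | intermediate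
11 | lithium (1-tosylindol-3-yl)acetylide | [Li+].[C-]#Cc1cn(S(=O)(=O)c2ccc(C)cc2)c2ccccc12 | intermediate
12 | lithium 2-(1-tosylindol-3-yl)ethynolate | [Li+].[O-]C#Cc1cn(S(=O)(=O)c2ccc(C)cc2)c2ccccc12 | intermediate
13 | 1-tosyl-3-[(triisopropylsilyloxy)ethynyl]indole | CC(C)[Si](C(C)C)(C(C)C)OC#Cc1cn(S(=O)(=O)c2ccc(C)cc2)c2ccccc12 | intermediate
14 | 3-(1-tosylindol-3-yl)buta-1,3-dien-1-one (vinylketene) | O=C=CC(=C)c1cn(S(=O)(=O)c2ccc(C)cc2)c2ccccc12 | intermediate
15 | 2-(1-tosylindol-3-yl)-4-[1-(1-tosylindol-3-yl)ethenyl]-3-(triisopropylsilyloxy)cyclobut-2-en-1-one (racemic) | O=C1C(c2cn(S(=O)(=O)c3ccc(C)cc3)c3ccccc23)=C(O[Si](C(C)C)(C(C)C)C(C)C)C1C(=C)c1cn(S(=O)(=O)c2ccc(C)cc2)c2ccccc12 | intermediate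
16 | (3E)-2,5-bis(1-tosylindol-3-yl)-3-(triisopropylsilyloxy)hexa-1,3,5-trien-1-one (dienylketene, ketene and vinyl cis) | O=C=C(c1cn(S(=O)(=O)c2ccc(C)cc2)c2ccccc12)/C(O[Si](C(C)C)(C(C)C)C(C)C)=C\C(=C)c1cn(S(=O)(=O)c2ccc(C)cc2)c2ccccc12 | intermediate
17 | 2,5-bis(1-tosylindol-3-yl)-3-(triisopropylsilyloxy)cyclohexa-2,4-dien-1-one | O=C1CC(c2cn(S(=O)(=O)c3ccc(C)cc3)c3ccccc23)=CC(O[Si](C(C)C)(C(C)C)C(C)C)=C1c1cn(S(=O)(=O)c2ccc(C)cc2)c2ccccc12 | intermediate
18 | 2,5-bis(1-tosylindol-3-yl)-3-(triisopropylsilyloxy)phenol | Oc1cc(-c2cn(S(=O)(=O)c3ccc(C)cc3)c3ccccc23)cc(O[Si](C(C)C)(C(C)C)C(C)C)c1-c1cn(S(=O)(=O)c2ccc(C)cc2)c2ccccc12 | intermediate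
19 | 2,5-bis(1-tosylindol-3-yl)benzene-1,3-diol | Oc1cc(-c2cn(S(=O)(=O)c3ccc(C)cc3)c3ccccc23)cc(O)c1-c1cn(S(=O)(=O)c2ccc(C)cc2)c2ccccc12 | intermediate
20 | 2-hydroxy-3,6-bis(1-tosylindol-3-yl)-1,4-benzoquinone | O=C1C=C(c2cn(S(=O)(=O)c3ccc(C)cc3)c3ccccc23)C(=O)C(O)=C1c1cn(S(=O)(=O)c2ccc(C)cc2)c2ccccc12 | intermediate
21 | 2-methoxy-3,6-bis(1-tosylindol-3-yl)-1,4-benzoquinone | O=C1C=C(c2cn(S(=O)(=O)c3ccc(C)cc3)c3ccccc23)C(=O)C(OC)=C1c1cn(S(=O)(=O)c2ccc(C)cc2)c2ccccc12 | intermediate
22 | 2-methoxy-3,6-bis(1-tosylindol-3-yl)benzene-1,4-diol | COc1c(O)c(-c2cn(S(=O)(=O)c3ccc(C)cc3)c3ccccc23)cc(O)c1-c1cn(S(=O)(=O)c2ccc(C)cc2)c2ccccc12 | intermediate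
23 | 3-methylbut-2-enal (prenal) | CC(C)=CC=O | starting material
24 | 7-methoxy-4-(2-methylprop-1-enyl)-2-phenyl-5,8-bis(1-tosylindol-3-yl)-4H-1,3,2-benzodioxaborinin-6-ol (racemic) | COc1c(O)c(-c2cn(S(=O)(=O)c3ccc(C)cc3)c3ccccc23)c2C(C=C(C)C)OB(c3ccccc3)Oc2c1-c1cn(S(=O)(=O)c2ccc(C)cc2)c2ccccc12 | intermediate
25 | (6Z)-4-hydroxy-3-methoxy-6-(3-methylbut-2-enylidene)-2,5-bis(1-tosylindol-3-yl)cyclohexa-2,4-dien-1-one (ortho-quinone methide) | COC1=C(c2cn(S(=O)(=O)c3ccc(C)cc3)c3ccccc23)C(=O)/C(=C\C=C(C)C)C(c2cn(S(=O)(=O)c3ccc(C)cc3)c3ccccc23)=C1O | intermediate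
26 | 7-methoxy-2,2-dimethyl-5,8-bis(1-tosylindol-3-yl)-2H-chromen-6-ol | COc1c(O)c(-c2cn(S(=O)(=O)c3ccc(C)cc3)c3ccccc23)c2C=CC(C)(C)Oc2c1-c1cn(S(=O)(=O)c2ccc(C)cc2)c2ccccc12 | intermediate
27 | kumbicin C, 5,8-di(1H-indol-3-yl)-7-methoxy-2,2-dimethyl-2H-chromen-6-ol | COc1c(O)c(-c2c[nH]c3ccccc23)c2c(c1-c1c[nH]c3ccccc13)OC(C)(C)C=C2 | target

**Step count**

Total step count: 13.
Longest linear sequence: 12 steps (steps 1 to 5 and 7 to 13, from indole); step 6 is the side branch from alkyne 6.

**Steps most likely to fail**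

Step 7. What may go wrong: on heating, silyl migration from oxygen to carbon in 13 (giving a silylketene) and O-acylation of the newly formed phenol by vinylketene 14 may outrun the [2+2] addition, which is slowed because the attacking alkyne carbon carries an aryl group. The fallback keeps the same ring construction but uses an ynol ether that cannot shift a silyl group and is reached by cross-coupling. Iodide 3 is coupled (Negishi coupling, Pd(PPh3)4, THF) with methoxyethynylzinc chloride F1, generated from chloroacetaldehyde dimethyl acetal with LiNEt2 and then ZnCl2, to give 3-(methoxyethynyl)-1-tosylindole F2. Heating F2 with cyclobutenone 10 in toluene should pass through vinylketene 14, 4-alkenylcyclobutenone F3, dienylketene F4 and cyclohexadienone F5 to 3-methoxy-2,5-bis(1-tosylindol-3-yl)phenol F6. Teuber oxidation of F6 with (KSO3)2NO, para to its only hydroxyl, returns to the route at methoxyquinone 21, so that steps 8 to 10 are no longer needed.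

Step 12. What may go wrong: bond formation at C4a, crowded by the neighbouring N-tosylindolyl group, may be too slow, so that re-oxidation of the hydroquinone and self-condensation of prenal dominate. In the fallback the five carbons are attached at the quinone stage and the pyran ring is closed by isomerization. Methoxyquinone 21 is treated with tributyl(3-methylbut-2-enyl)stannane and BF3·OEt2 in CH2Cl2 at −78 °C, the allylstannane adding to the only unsubstituted quinone carbon, to give 2-methoxy-5-(3-methylbut-2-enyl)-3,6-bis(1-tosylindol-3-yl)benzene-1,4-diol F7. Ag2O oxidizes it to 2-methoxy-5-(3-methylbut-2-enyl)-3,6-bis(1-tosylindol-3-yl)-1,4-benzoquinone F8. Heating F8 in pyridine enolizes it to ortho-quinone methide 25, whose oxa-6π closure gives chromenol 26, where the route is rejoined.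

Step 4. What may go wrong: dichloroketene, or trichloroacetyl chloride activated by ZnCl2, may attack the indole 2,3-bond, and the dichlorocyclobutenone may undergo 1,3-chlorine shift or hydrolysis before it is reduced. The fallback uses no ketene and buys the four-membered ring. Iodide 3 undergoes iodine–magnesium exchange with i-PrMgCl·LiCl (THF, −40 °C) to (1-tosylindol-3-yl)magnesium chloride F9, which adds to the carbonyl group of commercial 3-ethoxycyclobut-2-en-1-one to give 3-ethoxy-1-(1-tosylindol-3-yl)cyclobut-2-en-1-ol F10. Dilute aqueous HCl hydrolyses the enol ether with loss of water and allylic transposition and delivers cyclobutenone 10, where the route is rejoined; steps 4 and 5 are replaced and alkyne 6 is then needed only for step 6.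

**Further compounds**

F1 | step 7 | methoxyethynylzinc chloride | COC#C[Zn]Cl
F2 | step 7 | 3-(methoxyethynyl)-1-tosylindole | COC#Cc1cn(S(=O)(=O)c2ccc(C)cc2)c2ccccc12
F3 | step 7 | 3-methoxy-2-(1-tosylindol-3-yl)-4-[1-(1-tosylindol-3-yl)ethenyl]cyclobut-2-en-1-one (racemic) | O=C1C(c2cn(S(=O)(=O)c3ccc(C)cc3)c3ccccc23)=C(OC)C1C(=C)c1cn(S(=O)(=O)c2ccc(C)cc2)c2ccccc12
F4 | step 7 | (3E)-3-methoxy-2,5-bis(1-tosylindol-3-yl)hexa-1,3,5-trien-1-one | O=C=C(c1cn(S(=O)(=O)c2ccc(C)cc2)c2ccccc12)/C(OC)=C\C(=C)c1cn(S(=O)(=O)c2ccc(C)cc2)c2ccccc12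
F5 | step 7 | 3-methoxy-2,5-bis(1-tosylindol-3-yl)cyclohexa-2,4-dien-1-one | O=C1CC(c2cn(S(=O)(=O)c3ccc(C)cc3)c3ccccc23)=CC(OC)=C1c1cn(S(=O)(=O)c2ccc(C)cc2)c2ccccc12
F6 | step 7 | 3-methoxy-2,5-bis(1-tosylindol-3-yl)phenol | COc1cc(-c2cn(S(=O)(=O)c3ccc(C)cc3)c3ccccc23)cc(O)c1-c1cn(S(=O)(=O)c2ccc(C)cc2)c2ccccc12
F7 | step 12 | 2-methoxy-5-(3-methylbut-2-enyl)-3,6-bis(1-tosylindol-3-yl)benzene-1,4-diol | COc1c(O)c(-c2cn(S(=O)(=O)c3ccc(C)cc3)c3ccccc23)c(CC=C(C)C)c(O)c1-c1cn(S(=O)(=O)c2ccc(C)cc2)c2ccccc12
F8 | step 12 | 2-methoxy-5-(3-methylbut-2-enyl)-3,6-bis(1-tosylindol-3-yl)-1,4-benzoquinone | COC1=C(c2cn(S(=O)(=O)c3ccc(C)cc3)c3ccccc23)C(=O)C(CC=C(C)C)=C(c2cn(S(=O)(=O)c3ccc(C)cc3)c3ccccc23)C1=O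
F9 | step 4 | (1-tosylindol-3-yl)magnesium chloride | Cc1ccc(cc1)S(=O)(=O)n1cc([Mg]Cl)c2ccccc12
F10 | step 4 | 3-ethoxy-1-(1-tosylindol-3-yl)cyclobut-2-en-1-ol | CCOC1=CC(O)(C1)c1cn(S(=O)(=O)c2ccc(C)cc2)c2ccccc12
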